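The isoflavone is cut at the C3–C1' bond between pyranone ring C and ring B. Ring B is carried as 2,3-dimethoxy-1,4-benzoquinone, whose two ring C–H positions are equivalent, and the nucleophilic C3–H of the O1–C2=C3 enol ether of a 3-unsubstituted chromone is joined to it by a palladium-catalysed dehydrogenative coupling, so neither partner needs a halide or boron handle. The coupling precursor is 5,7-bis(benzyloxy)-6-methoxychromen-4-one, built from methyl 4-O-methylgallate through a symmetric phenol. After the coupling the quinone is reduced and O-methylated to the 2',3',4',5'-tetramethoxyphenyl ring, and hydrogenolysis frees the 5- and 7-hydroxyls.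

Key step: step 8

Remark: the target and all intermediates are achiral; the only stereo element on the route is the E geometry of enaminone 10, which is lost on ring closure. The coupled quinone is named with lowest locants as a 5-aryl-2,3-dimethoxy-1,4-benzoquinone.

Step 1
Reactants: 1 methyl 3,5-dihydroxy-4-methoxybenzoate; 2 benzyl bromide
Product: 3 methyl 3,5-bis(benzyloxy)-4-methoxybenzoate
Conditions: BnBr (2.3 equiv), K2CO3, DMF, 60 °C
Reagents that add atoms: benzyl bromide (compound 2), BrCc1ccccc1
Why: Williamson ether synthesis; both phenols are alkylated by the benzylic bromide under carbonate while the methyl ester is inert.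

Step 2
Reactants: 3 methyl 3,5-bis(benzyloxy)-4-methoxybenzoate
Product: 4 [3,5-bis(benzyloxy)-4-methoxyphenyl]methanol
Conditions: LiAlH4, THF, 0 °C to rt; aqueous work-up
Reagents that add atoms: none
Why: Hydride reduction of the ester to the primary benzylic alcohol; benzyl and methyl aryl ethers are not touched by LiAlH4.

Step 3
Reactants: 4 [3,5-bis(benzyloxy)-4-methoxyphenyl]methanol
Product: 5 3,5-bis(benzyloxy)-4-methoxybenzaldehyde
Conditions: MnO2 (activated, excess), CH2Cl2, rt
Reagents that add atoms: none
Why: Selective heterogeneous oxidation of a benzylic alcohol with MnO2, which should stop cleanly at the aldehyde.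

Step 4
Reactants: 5 3,5-bis(benzyloxy)-4-methoxybenzaldehyde
Product: 7 3,5-bis(benzyloxy)-4-methoxyphenol, via aryl formate 6 (not isolated)
Conditions: mCPBA, CH2Cl2, 0 °C to rt; excess peracid quenched (aq. Na2S2O3), solvent exchanged; then K2CO3 (cat.), MeOH, rt
Reagents that add atoms: 3-chloroperoxybenzoic acid (mCPBA), O=C(OO)c1cccc(Cl)c1
Why: Baeyer–Villiger (Dakin-type) oxidation in which the electron-rich aryl group with its para methoxy substituent migrates in preference to hydrogen, followed by base-catalysed transesterification of the formate with methanol.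

Step 5
Reactants: 7 3,5-bis(benzyloxy)-4-methoxyphenol
Product: 9 1-[2,4-bis(benzyloxy)-6-hydroxy-3-methoxyphenyl]ethanone, via difluoroboron chelate 8 (not isolated)
Conditions: Ac2O, BF3·OEt2, CH2Cl2, 0 °C to rt; then H2O/MeOH, 50 °C
Reagents that add atoms: acetic anhydride, CC(=O)OC(C)=O
Why: Friedel–Crafts (Fries-type) ortho C-acylation of a phloroglucinol-like ring whose two positions ortho to the free hydroxyl are equivalent by symmetry, so only one ketone can form; the ketone is held as its O,O-difluoroboron chelate, which resists a second acylation and is hydrolysed on aqueous work-up, and the low temperature should spare the benzyl ether next to the new carbonyl.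

Step 6
Reactants: 9 1-[2,4-bis(benzyloxy)-6-hydroxy-3-methoxyphenyl]ethanone
Product: 11 5,7-bis(benzyloxy)-6-methoxy-4H-chromen-4-one, via enaminone 10 (not isolated)
Conditions: DMF-DMA (neat), 95 °C; evaporate; then AcOH, 90 °C
Reagents that add atoms: N,N-dimethylformamide dimethyl acetal, COC(OC)N(C)C
Why: Condensation of the methyl ketone with the amide acetal gives the E-enaminone, and acid-promoted addition of the phenolic hydroxyl to its β-carbon with loss of dimethylamine closes pyranone ring C (enaminone chromone synthesis), leaving C2 and C3 unsubstituted.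

Step 7
Reactants: 12 1,2,3,4-tetramethoxybenzene
Product: 13 2,3-dimethoxy-1,4-benzoquinone
Conditions: (NH4)2Ce(NO3)6 (2.5 equiv), MeCN/H2O, 0 °C
Reagents that add atoms: water, O
Why: Oxidative demethylation of a para-dimethoxyarene by a one-electron oxidant; water adds to the arene radical cation at the two para ipso carbons and methanol is expelled, giving the para-quinone with the 2,3-methoxy groups kept as vinylogous esters.

Step 8
Reactants: 11 5,7-bis(benzyloxy)-6-methoxy-4H-chromen-4-one; 13 2,3-dimethoxy-1,4-benzoquinone
Product: 14 5-[5,7-bis(benzyloxy)-6-methoxy-4-oxo-4H-chromen-3-yl]-2,3-dimethoxycyclohexa-2,5-diene-1,4-dione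
Conditions: Pd(OAc)2 (20 mol%), Cu(OAc)2 (2.5 equiv), 13 (3 equiv), PivOH, 100 °C
Reagents that add atoms: none
Why: Carboxylate-assisted electrophilic palladation by divalent palladium at C3 of 11 should give a 3-chromonyl palladium carboxylate, which adds across the unsubstituted C=C of quinone 13; β-hydride elimination (or enolisation to the arylhydroquinone and reoxidation) then gives the arylquinone, and Cu(OAc)2 returns zerovalent palladium to the divalent state. The closest known reaction type is the Fujiwara–Moritani (oxidative Heck) C3–H coupling of chromones with quinones and acrylates under Pd(OAc)2 with a copper or silver carboxylate in pivalic acid. No ring is closed and no stereocentre is formed, so the step only has to control the site on each partner. C3 should win over C2 because O1 donates through C2=C3 and makes C3 the nucleophilic carbon, while C2 is the electrophilic β-carbon of the enone, and because the electron-poor quinone acts as the acceptor and is not palladated itself. C8 is flanked by O1 and the 7-benzyloxy group and is hindered for concerted metalation, and C5 is substituted so carbonyl-directed peri palladation is excluded. The two quinone C–H bonds are equivalent by mirror symmetry, excess 13 suppresses double chromonylation, and any product left at the hydroquinone level converges with the main material in step 9.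

Step 9
Reactants: 14 5-[5,7-bis(benzyloxy)-6-methoxy-4-oxo-4H-chromen-3-yl]-2,3-dimethoxycyclohexa-2,5-diene-1,4-dione
Product: 15 5,7-bis(benzyloxy)-3-(2,5-dihydroxy-3,4-dimethoxyphenyl)-6-methoxy-4H-chromen-4-one
Conditions: Na2S2O4, THF/H2O, rt, Ar
Reagents that add atoms: none
Why: Two-electron reduction of the quinone to the hydroquinone by dithionite, to which the chromone and the benzyl ethers are inert; the air-sensitive product is carried on at once under argon.

Step 10
Reactants: 15 5,7-bis(benzyloxy)-3-(2,5-dihydroxy-3,4-dimethoxyphenyl)-6-methoxy-4H-chromen-4-one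
Product: 16 5,7-bis(benzyloxy)-6-methoxy-3-(2,3,4,5-tetramethoxyphenyl)-4H-chromen-4-one
Conditions: MeI (excess), K2CO3, DMF, rt to 40 °C, Ar
Reagents that add atoms: iodomethane, CI
Why: Williamson O-methylation of the two hydroquinone hydroxyls; attack of the 2'-phenoxide on C2 would be a disfavoured 5-endo-trig closure, so the open isoflavone should persist and be methylated.

Step 11
Reactants: 16 5,7-bis(benzyloxy)-6-methoxy-3-(2,3,4,5-tetramethoxyphenyl)-4H-chromen-4-one
Product: 17 irisjaponin A, 5,7-dihydroxy-6-methoxy-3-(2,3,4,5-tetramethoxyphenyl)-4H-chromen-4-one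
Conditions: H2 (1 atm), Pd/C (10 wt%), EtOAc/MeOH, rt
Reagents that add atoms: none
Why: Catalytic hydrogenolysis of the two benzylic C–O bonds, with the five methyl ethers inert; the reaction is stopped once both benzyl groups are gone so that the C2=C3 bond of ring C is not reduced.

Compound list
1 | methyl 3,5-dihydroxy-4-methoxybenzoate (methyl 4-O-methylgallate) | COC(=O)c1cc(O)c(OC)c(O)c1 | starting material
2 | benzyl bromide | BrCc1ccccc1 | starting material
3 | methyl 3,5-bis(benzyloxy)-4-methoxybenzoate | COC(=O)c1cc(OCc2ccccc2)c(OC)c(OCc2ccccc2)c1 | intermediate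
4 | [3,5-bis(benzyloxy)-4-methoxyphenyl]methanol | OCc1cc(OCc2ccccc2)c(OC)c(OCc2ccccc2)c1 | intermediate
5 | 3,5-bis(benzyloxy)-4-methoxybenzaldehyde | O=Cc1cc(OCc2ccccc2)c(OC)c(OCc2ccccc2)c1 | intermediate
6 | 3,5-bis(benzyloxy)-4-methoxyphenyl formate (not isolated) | O=COc1cc(OCc2ccccc2)c(OC)c(OCc2ccccc2)c1 | intermediate
7 | 3,5-bis(benzyloxy)-4-methoxyphenol | Oc1cc(OCc2ccccc2)c(OC)c(OCc2ccccc2)c1 | intermediate
8 | difluoroboron chelate of ketone 9, a six-membered O–BF2–O ring between the phenolate oxygen and the acetyl oxygen (not isolated) | CC1=[O+][B-](F)(F)Oc2cc(OCc3ccccc3)c(OC)c(OCc3ccccc3)c12 | intermediate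
9 | 1-[2,4-bis(benzyloxy)-6-hydroxy-3-methoxyphenyl]ethanone | CC(=O)c1c(O)cc(OCc2ccccc2)c(OC)c1OCc1ccccc1 | intermediate
10 | (2E)-1-[2,4-bis(benzyloxy)-6-hydroxy-3-methoxyphenyl]-3-(dimethylamino)prop-2-en-1-one (not isolated) | CN(C)/C=C/C(=O)c1c(O)cc(OCc2ccccc2)c(OC)c1OCc1ccccc1 | intermediate
11 | 5,7-bis(benzyloxy)-6-methoxy-4H-chromen-4-one | COc1c(OCc2ccccc2)cc2occc(=O)c2c1OCc1ccccc1 | intermediate
12 | 1,2,3,4-tetramethoxybenzene | COc1ccc(OC)c(OC)c1OC | starting material
13 | 2,3-dimethoxy-1,4-benzoquinone | COC1=C(OC)C(=O)C=CC1=O | intermediate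
14 | 5-[5,7-bis(benzyloxy)-6-methoxy-4-oxo-4H-chromen-3-yl]-2,3-dimethoxycyclohexa-2,5-diene-1,4-dione | COC1=C(OC)C(=O)C(c2coc3cc(OCc4ccccc4)c(OC)c(OCc4ccccc4)c3c2=O)=CC1=O | intermediate
15 | 5,7-bis(benzyloxy)-3-(2,5-dihydroxy-3,4-dimethoxyphenyl)-6-methoxy-4H-chromen-4-one | COc1c(O)cc(-c2coc3cc(OCc4ccccc4)c(OC)c(OCc4ccccc4)c3c2=O)c(O)c1OC | intermediate
16 | 5,7-bis(benzyloxy)-6-methoxy-3-(2,3,4,5-tetramethoxyphenyl)-4H-chromen-4-one | COc1cc(-c2coc3cc(OCc4ccccc4)c(OC)c(OCc4ccccc4)c3c2=O)c(OC)c(OC)c1OC | intermediate
17 | irisjaponin A, 5,7-dihydroxy-6-methoxy-3-(2,3,4,5-tetramethoxyphenyl)-4H-chromen-4-one | COc1cc(-c2coc3cc(O)c(OC)c(O)c3c2=O)c(OC)c(OC)c1OC | target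

Total step count: 11.
Longest linear sequence: 10 steps (steps 1 to 6, then 8 to 11); step 7 is a one-step side branch.

Steps most likely to fail

Step 8. The coupling may lose site control (palladation at C8 or C2 instead of C3), may run on to double chromonylation of the quinone, or may erode the 5-benzyl ether in hot pivalic acid. The fallback replaces the C–H coupling by a halide–boron cross-coupling. Enaminone 10 is isolated after the first stage of step 6 and cyclised with I2 in CHCl3 at rt to 5,7-bis(benzyloxy)-3-iodo-6-methoxy-4H-chromen-4-one F1. Separately, 12 is brominated (NBS, MeCN, rt) to 1-bromo-2,3,4,5-tetramethoxybenzene F2, which is borylated (B2pin2, PdCl2(dppf), KOAc, dioxane, 90 °C) to 4,4,5,5-tetramethyl-2-(2,3,4,5-tetramethoxyphenyl)-1,3,2-dioxaborolane F3. Suzuki–Miyaura coupling of F1 with F3 (Pd(PPh3)4, K2CO3, dioxane/H2O, 85 °C) should give 16. The fallback sets out from 10 and 12 and rejoins the route at 16.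

Step 5. The Lewis acid may cleave or shift the benzyl ether next to the new carbonyl, or the reaction may stop at O-acetylation. The fallback avoids acid altogether. Phenol 7 is formylated ortho to the hydroxyl through its magnesium phenoxide (MgCl2, Et3N, paraformaldehyde, MeCN, reflux) to 2,4-bis(benzyloxy)-6-hydroxy-3-methoxybenzaldehyde F4. Addition of MeMgBr (excess, THF, 0 °C) gives racemic 3,5-bis(benzyloxy)-2-(1-hydroxyethyl)-4-methoxyphenol F5, and MnO2 in CH2Cl2 oxidises the benzylic alcohol to ketone 9. The fallback sets out from 7 and rejoins at 9.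

Step 11. Hydrogenation may continue into saturation of the C2=C3 bond of ring C, or may stall before both ethers are cleaved. The fallback is a Lewis-acid debenzylation of 16 with BCl3 and pentamethylbenzene as benzyl cation scavenger in CH2Cl2 at −78 °C. The benzyl ethers, the 5-O-benzyl being activated by chelation to the C4 carbonyl, should cleave well before any aryl methyl ether at this temperature. The fallback sets out from 16 and gives 17 directly, with no new intermediate.

Further compounds
F1 | step 8 | 5,7-bis(benzyloxy)-3-iodo-6-methoxy-4H-chromen-4-one | COc1c(OCc2ccccc2)cc2occ(I)c(=O)c2c1OCc1ccccc1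
F2 | step 8 | 1-bromo-2,3,4,5-tetramethoxybenzene | COc1cc(Br)c(OC)c(OC)c1OC
F3 | step 8 | 4,4,5,5-tetramethyl-2-(2,3,4,5-tetramethoxyphenyl)-1,3,2-dioxaborolane | COc1cc(B2OC(C)(C)C(C)(C)O2)c(OC)c(OC)c1OC
F4 | step 5 | 2,4-bis(benzyloxy)-6-hydroxy-3-methoxybenzaldehyde | O=Cc1c(O)cc(OCc2ccccc2)c(OC)c1OCc1ccccc1
F5 | step 5 | 3,5-bis(benzyloxy)-2-(1-hydroxyethyl)-4-methoxyphenol (racemic) | CC(O)c1c(O)cc(OCc2ccccc2)c(OC)c1OCc1ccccc1
F0 | step 11 | none | none
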